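The route is built around one sp3–sp2 cross-coupling. It cuts the C(sp3)–C(sp2) bond between the last methylene of the CH2CH2CH2 linker (counted from the methyl-bearing S stereocentre) and the methyl-bearing carbon of the neighbouring E-trisubstituted alkene. One B-alkyl Suzuki–Miyaura coupling makes this bond and joins both halves. Its precursor is an O-SEM-protected (E)-5-ylidene tetronate (ring A, stereocentre and exocyclic alkene already in place) whose terminal vinyl group is hydroborated with 9-BBN. The borane is coupled, with retention, to an (E)-2-iodoalk-2-ene carrying the second alkene and the 3-furyl ring (ring B). The step exploits the allylic CH2–C(CH3)=CH junction: the linker is a latent allyl group.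

Key step: step 14

Remark: the exocyclic alkene of ring A is taken as drawn, E (side chain cis to the C4 oxygen); because aldol–dehydration would favour the Z isomer, the geometry is set in an α-acyloxy acrylate of defined geometry and carried into the ring.

Step 1
Reactants: 1 (R)-4-benzyl-3-propanoyl-1,3-oxazolidin-2-one
Product: 2 (4R)-4-benzyl-3-[(2S)-2-methylpent-4-enoyl]-1,3-oxazolidin-2-one
Conditions: NaN(SiMe3)2, THF, −78 °C; allyl iodide, −78 → −45 °C
Reagents that add atoms: allyl iodide, C=CCI
Why: Evans asymmetric alkylation, in which the chelated Z sodium enolate is allylated on the face opposite the benzyl group, which sets the (S)-methyl stereocentre.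

Step 2
Reactants: 2 (4R)-4-benzyl-3-[(2S)-2-methylpent-4-enoyl]-1,3-oxazolidin-2-one
Product: 3 (2S)-2-methylpent-4-en-1-ol
Conditions: LiBH4, MeOH (1 equiv), Et2O, 0 °C
Reagents that add atoms: none
Why: Reductive cleavage of the imide by LiBH4 (hydride attack at the exocyclic carbonyl) should release the primary alcohol and the recoverable auxiliary without touching the stereocentre.

Step 3
Reactants: 3 (2S)-2-methylpent-4-en-1-ol
Product: 4 (2S)-2-methylpent-4-enal
Conditions: Dess–Martin periodinane, CH2Cl2, 0 °C → rt; used at once as a solution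
Reagents that add atoms: none
Why: Dess–Martin oxidation of the primary alcohol is mild and non-basic, so the volatile α-chiral aldehyde should form without epimerisation.

Step 4
Reactants: 5 methyl 2-[bis(2,2,2-trifluoroethoxy)phosphoryl]acetate
Product: 6 methyl 2-[bis(2,2,2-trifluoroethoxy)phosphoryl]-2-bromoacetate (racemic)
Conditions: NaH (2.1 equiv), THF, 0 °C; N-bromosuccinimide (1.0 equiv), −78 → 0 °C; AcOH
Reagents that add atoms: N-bromosuccinimide, O=C1CCC(=O)N1Br
Why: Electrophilic α-bromination of the phosphonoacetate carbanion, in which the second equivalent of NaH keeps the product as its anion so that only one bromine should be introduced.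

Step 5
Reactants: 4 (2S)-2-methylpent-4-enal; 6 methyl 2-[bis(2,2,2-trifluoroethoxy)phosphoryl]-2-bromoacetate
Product: 7 methyl (2E,4S)-2-bromo-4-methylhepta-2,6-dienoate
Conditions: KOt-Bu, 18-crown-6, THF, −78 °C
Reagents that add atoms: none
Why: Horner–Wadsworth–Emmons olefination under Still–Gennari-type kinetic control (trifluoroethyl phosphonate, dissociated potassium salt), which should place the aldehyde substituent cis to the ester and so give the E α-bromoacrylate, the low temperature sparing the α-stereocentre.

Step 6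
Reactants: 7 methyl (2E,4S)-2-bromo-4-methylhepta-2,6-dienoate; 8 propanoic acid
Product: 9 methyl (2E,4S)-4-methyl-2-(propanoyloxy)hepta-2,6-dienoate
Conditions: CuI (20 mol %), trans-N,N′-dimethylcyclohexane-1,2-diamine (40 mol %), Cs2CO3, THF, 60 °C
Reagents that add atoms: none
Why: Ullmann-type C–O coupling of an alkenyl bromide with a carboxylate at monovalent copper, which proceeds by oxidative addition and reductive elimination with retention of alkene geometry, so the enol ester should keep the side chain cis to the methyl ester.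

Step 7
Reactants: 9 methyl (2E,4S)-4-methyl-2-(propanoyloxy)hepta-2,6-dienoate
Product: 11 (5E)-3-methyl-5-[(2S)-2-methylpent-4-en-1-ylidene]-4-{[2-(trimethylsilyl)ethoxy]methoxy}furan-2(5H)-one, via lithium tetronate 10 (not isolated)
Conditions: LiN(SiMe3)2 (2.2 equiv), THF, −78 → −20 °C; then SEMCl, DMPU, −20 °C → rt
Reagents that add atoms: 2-(trimethylsilyl)ethoxymethyl chloride, C[Si](C)(C)CCOCCl
Why: Lacey–Dieckmann condensation, in which the propanoate enolate attacks the neighbouring methyl ester (5-exo-trig) so that the enol ester geometry becomes the E-ylidene of ring A, followed by O-alkylation of the tetronate at O4 by the hard chloromethyl ether.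

Step 8
Reactants: 12 pent-3-yn-1-ol
Product: 13 5-iodopent-2-yne
Conditions: PPh3, imidazole, I2, CH2Cl2, 0 °C → rt
Reagents that add atoms: iodine, II
Why: Appel-type iodination, an SN2 displacement of the oxyphosphonium group by iodide at a primary carbon.

Step 9
Reactants: 13 5-iodopent-2-yne
Product: 14 pent-3-yn-1-ylzinc iodide (kept as a titrated THF solution of its LiCl complex)
Conditions: Zn dust (activated with cat. BrCH2CH2Br and Me3SiCl), LiCl, THF, 40 °C; iodometric titration
Reagents that add atoms: Zn dust, [Zn]
Why: LiCl-promoted direct insertion of zinc into the primary C–I bond, to which the internal alkyne is inert; the stock solution is prepared once and serves both Negishi couplings (steps 10 and 12).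

Step 10
Reactants: 14 pent-3-yn-1-ylzinc iodide; 15 3-bromofuran
Product: 16 3-(pent-3-yn-1-yl)furan
Conditions: Pd(OAc)2 (2 mol %), SPhos (4 mol %), THF, rt
Reagents that add atoms: none
Why: Negishi sp3–sp2 coupling of the primary alkylzinc iodide with the heteroaryl bromide, the bulky biarylphosphine favouring reductive elimination over β-hydride elimination.

Step 11
Reactants: 16 3-(pent-3-yn-1-yl)furan
Product: 18 3-[(3E)-4-iodopent-3-en-1-yl]furan, via alkenylzirconocene chloride 17 (not isolated)
Conditions: Cp2Zr(H)Cl (2.5 equiv), THF, 50 °C; then I2, THF, 0 °C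
Reagents that add atoms: iodine, II
Why: Hydrozirconation–iodination, in which syn addition of Zr–H and equilibration with excess Cp2Zr(H)Cl should place zirconium on the less hindered methyl-bearing carbon and iodinolysis with retention should give the E iodide.

Step 12
Reactants: 18 3-[(3E)-4-iodopent-3-en-1-yl]furan; 14 pent-3-yn-1-ylzinc iodide
Product: 19 3-[(3E)-4-methylnon-3-en-7-yn-1-yl]furan
Conditions: Pd(PPh3)4 (5 mol %), THF, rt → 40 °C
Reagents that add atoms: none
Why: Negishi sp3–sp2 coupling with a second portion of the zinc reagent from step 9, whose stereoretentive oxidative addition and reductive elimination should carry the E geometry of the alkenyl iodide into the trisubstituted alkene.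

Step 13
Reactants: 19 3-[(3E)-4-methylnon-3-en-7-yn-1-yl]furan
Product: 21 3-[(3E,7E)-8-iodo-4-methylnona-3,7-dien-1-yl]furan, via alkenylzirconocene chloride 20 (not isolated)
Conditions: Cp2Zr(H)Cl (2.5 equiv), THF, 50 °C; then I2, THF, 0 °C
Reagents that add atoms: iodine, II
Why: Hydrozirconation–iodination as in step 11, the alkyne reacting far faster than the trisubstituted alkene and the furan, with zirconium settling on the methyl-bearing carbon and iodinolysis with retention giving the E iodide.

Step 14
Reactants: 11 (5E)-3-methyl-5-[(2S)-2-methylpent-4-en-1-ylidene]-4-{[2-(trimethylsilyl)ethoxy]methoxy}furan-2(5H)-one; 21 3-[(3E,7E)-8-iodo-4-methylnona-3,7-dien-1-yl]furan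
Product: 23 (5E)-5-[(2S,6E,10E)-13-(furan-3-yl)-2,6,10-trimethyltrideca-6,10-dien-1-ylidene]-3-methyl-4-{[2-(trimethylsilyl)ethoxy]methoxy}furan-2(5H)-one, via B-alkyl-9-BBN adduct 22 (not isolated)
Conditions: 9-BBN dimer, THF, 0 °C → rt; then 21, PdCl2(dppf) (5 mol %), AsPh3 (10 mol %), Cs2CO3, DMF/H2O, rt
Reagents that add atoms: none
Why: 9-BBN adds syn and anti-Markovnikov to the monosubstituted alkene of 11, so boron ends on the terminal carbon (22). Zerovalent palladium inserts into the C–I bond of 21, the borate formed from 22 and base transfers its primary alkyl group to palladium, and reductive elimination forms the CH2–C(CH3)= bond; this is a B-alkyl Suzuki–Miyaura coupling, a known reaction type for primary alkyl-9-BBN reagents and trisubstituted alkenyl iodides. No ring is closed and no stereocentre is created; the S centre lies three bonds from boron and is not touched. The E geometry of the new trisubstituted alkene is inherited from 21 because oxidative addition and reductive elimination are stereoretentive. Chemoselective hydroboration is secured by the steric demand of 9-BBN, which should leave the conjugated tri- and tetrasubstituted alkenes and the lactone carbonyl of ring A alone. β-Hydride elimination should be outrun by reductive elimination thanks to the wide bite angle of dppf, and the mild base at room temperature should spare the SEM vinylogous ester and the E-ylidene.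

Step 15
Reactants: 23 (5E)-5-[(2S,6E,10E)-13-(furan-3-yl)-2,6,10-trimethyltrideca-6,10-dien-1-ylidene]-3-methyl-4-{[2-(trimethylsilyl)ethoxy]methoxy}furan-2(5H)-one
Product: 24 (5E)-5-[(2S,6E,10E)-13-(furan-3-yl)-2,6,10-trimethyltrideca-6,10-dien-1-ylidene]-4-hydroxy-3-methylfuran-2(5H)-one
Conditions: Bu4NF, THF, 0 °C → rt; then cold 0.5 M HCl work-up
Reagents that add atoms: none
Why: Fluoride-induced fragmentation of the SEM group (attack at silicon, loss of ethene and formaldehyde) should release the weakly basic tetronate under conditions that leave the E-ylidene, the furan and the stereocentre untouched.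

Step 16
Reactants: 24 (5E)-5-[(2S,6E,10E)-13-(furan-3-yl)-2,6,10-trimethyltrideca-6,10-dien-1-ylidene]-4-hydroxy-3-methylfuran-2(5H)-one; 25 hexadecanoyl chloride
Product: 26 (2E)-2-[(2S,6E,10E)-13-(furan-3-yl)-2,6,10-trimethyltrideca-6,10-dien-1-ylidene]-4-methyl-5-oxo-2,5-dihydrofuran-3-yl hexadecanoate (target)
Conditions: Et3N, CH2Cl2, −20 → 0 °C
Reagents that add atoms: none
Why: O-Acylation of the tetronic acid at O4 by the acid chloride (Schotten–Baumann-type, amine base), run cold and without an acyl-transfer catalyst so that the enol ester should form without acyl migration or alkene isomerisation.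

Compound list
1 | (R)-4-benzyl-3-propanoyl-1,3-oxazolidin-2-one | CCC(=O)N1[C@H](Cc2ccccc2)COC1=O | starting material
2 | (4R)-4-benzyl-3-[(2S)-2-methylpent-4-enoyl]-1,3-oxazolidin-2-one | C=CC[C@H](C)C(=O)N1[C@H](Cc2ccccc2)COC1=O | intermediate
3 | (2S)-2-methylpent-4-en-1-ol | C=CC[C@H](C)CO | intermediate
4 | (2S)-2-methylpent-4-enal | C=CC[C@H](C)C=O | intermediate
5 | methyl 2-[bis(2,2,2-trifluoroethoxy)phosphoryl]acetate | COC(=O)CP(=O)(OCC(F)(F)F)OCC(F)(F)F | starting material
6 | methyl 2-[bis(2,2,2-trifluoroethoxy)phosphoryl]-2-bromoacetate (racemic) | COC(=O)C(Br)P(=O)(OCC(F)(F)F)OCC(F)(F)F | intermediate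
7 | methyl (2E,4S)-2-bromo-4-methylhepta-2,6-dienoate | C=CC[C@H](C)/C=C(/Br)C(=O)OC | intermediate
8 | propanoic acid | CCC(=O)O | starting material
9 | methyl (2E,4S)-4-methyl-2-(propanoyloxy)hepta-2,6-dienoate | C=CC[C@H](C)/C=C(/OC(=O)CC)C(=O)OC | intermediate
10 | lithium (2E)-4-methyl-2-[(2S)-2-methylpent-4-en-1-ylidene]-5-oxo-2,5-dihydrofuran-3-olate | [Li+].[O-]C1=C(C)C(=O)O/C1=C/[C@@H](C)CC=C | intermediate
11 | (5E)-3-methyl-5-[(2S)-2-methylpent-4-en-1-ylidene]-4-{[2-(trimethylsilyl)ethoxy]methoxy}furan-2(5H)-one | C[Si](C)(C)CCOCOC1=C(C)C(=O)O/C1=C/[C@@H](C)CC=C | intermediate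
12 | pent-3-yn-1-ol | CC#CCCO | starting material
13 | 5-iodopent-2-yne | CC#CCCI | intermediate
14 | pent-3-yn-1-ylzinc iodide | CC#CCC[Zn]I | intermediate
15 | 3-bromofuran | Brc1ccoc1 | starting material
16 | 3-(pent-3-yn-1-yl)furan | CC#CCCc1ccoc1 | intermediate
17 | chlorobis(cyclopentadienyl)[(2E)-5-(furan-3-yl)pent-2-en-2-yl]zirconium | Cl[Zr](C1C=CC=C1)(C1C=CC=C1)/C(C)=C/CCc1ccoc1 | intermediate
18 | 3-[(3E)-4-iodopent-3-en-1-yl]furan | I/C(C)=C/CCc1ccoc1 | intermediate
19 | 3-[(3E)-4-methylnon-3-en-7-yn-1-yl]furan | CC#CCC/C(C)=C/CCc1ccoc1 | intermediate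
20 | chlorobis(cyclopentadienyl)[(2E,6E)-9-(furan-3-yl)-6-methylnona-2,6-dien-2-yl]zirconium | Cl[Zr](C1C=CC=C1)(C1C=CC=C1)/C(C)=C/CC/C(C)=C/CCc1ccoc1 | intermediate
21 | 3-[(3E,7E)-8-iodo-4-methylnona-3,7-dien-1-yl]furan | I/C(C)=C/CC/C(C)=C/CCc1ccoc1 | intermediate
22 | 9-{(4S)-4-methyl-5-[(2E)-4-methyl-5-oxo-3-{[2-(trimethylsilyl)ethoxy]methoxy}furan-2(5H)-ylidene]pentyl}-9-borabicyclo[3.3.1]nonane | C[Si](C)(C)CCOCOC1=C(C)C(=O)O/C1=C/[C@@H](C)CCCB1C2CCCC1CCC2 | intermediate
23 | (5E)-5-[(2S,6E,10E)-13-(furan-3-yl)-2,6,10-trimethyltrideca-6,10-dien-1-ylidene]-3-methyl-4-{[2-(trimethylsilyl)ethoxy]methoxy}furan-2(5H)-one | C[Si](C)(C)CCOCOC1=C(C)C(=O)O/C1=C/[C@@H](C)CCC/C(C)=C/CC/C(C)=C/CCc1ccoc1 | intermediate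
24 | (5E)-5-[(2S,6E,10E)-13-(furan-3-yl)-2,6,10-trimethyltrideca-6,10-dien-1-ylidene]-4-hydroxy-3-methylfuran-2(5H)-one | OC1=C(C)C(=O)O/C1=C/[C@@H](C)CCC/C(C)=C/CC/C(C)=C/CCc1ccoc1 | intermediate
25 | hexadecanoyl chloride | CCCCCCCCCCCCCCCC(=O)Cl | starting material
26 | (2E)-2-[(2S,6E,10E)-13-(furan-3-yl)-2,6,10-trimethyltrideca-6,10-dien-1-ylidene]-4-methyl-5-oxo-2,5-dihydrofuran-3-yl hexadecanoate | CCCCCCCCCCCCCCCC(=O)OC1=C(C)C(=O)O/C1=C/[C@@H](C)CCC/C(C)=C/CC/C(C)=C/CCc1ccoc1 | target

Total step count: 16.
Longest linear sequence: 9 steps (steps 1, 2, 3, 5, 6, 7, 14, 15, 16, from compound 1). The right-hand branch from 12 is equally long (steps 8–16).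

Steps most likely to fail

Step 6. At the temperature the copper catalyst needs, the bromoacrylate may lose its geometry through reversible conjugate addition of the carboxylate, or may be reduced instead of coupled. The fallback makes the C–O bond through boron. Setting out from 7, Miyaura borylation (B2pin2, PdCl2(dppf), KOAc, dioxane, 80 °C) should give methyl (2Z,4S)-4-methyl-2-(4,4,5,5-tetramethyl-1,3,2-dioxaborolan-2-yl)hepta-2,6-dienoate F1 with retention. A Chan–Lam-type oxidative coupling of F1 with propanoic acid 8 (Cu(OAc)2, Et3N, molecular sieves, air, CH2Cl2, rt), also stereoretentive, comes back to the route at 9.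

Step 7. The propanoate enolate may fragment to methylketene and the keto ester enolate, or the base may deprotonate the allylic γ-position, which would erode the E geometry and the stereocentre; alkylation at O2 instead of O4 is a further risk. The fallback avoids the ester enolate and sets out from aldehyde 4. Commercial 4-hydroxy-3-methylfuran-2(5H)-one is converted with SEMCl and i-Pr2NEt into 3-methyl-4-{[2-(trimethylsilyl)ethoxy]methoxy}furan-2(5H)-one F2, and then with t-BuMe2SiOTf and Et3N into tert-butyl(dimethyl)[(3-methyl-4-{[2-(trimethylsilyl)ethoxy]methoxy}furan-2-yl)oxy]silane F3. A fluoride-promoted vinylogous Mukaiyama aldol addition of F3 to 4 should give the 5-(1-hydroxyalkyl) adducts. From these the 5,1′-like diastereomer (5S)-5-[(1S,2S)-1-hydroxy-2-methylpent-4-en-1-yl]-3-methyl-4-{[2-(trimethylsilyl)ethoxy]methoxy}furan-2(5H)-one F4 is separated; its 5R,1′R counterpart behaves the same way. Stereospecific anti-elimination of water under Mitsunobu-type conditions (PPh3, diethyl azodicarboxylate, THF) should then give the E-ylidene and comes back to the route at 11.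

Step 13 (the same holds for step 11). Equilibration of the two regioisomeric alkenylzirconium species may stay incomplete, so that some zirconium, and then iodine, ends on the wrong alkyne carbon and a regioisomer is carried into the coupling. The fallback fixes the regiochemistry with silicon and sets out from 18. Negishi coupling with [4-(trimethylsilyl)but-3-yn-1-yl]zinc iodide (Pd(PPh3)4, THF) should give 3-[(3E)-4-methyl-8-(trimethylsilyl)oct-3-en-7-yn-1-yl]furan F5. Hydroalumination with i-Bu2AlH in heptane at 50 °C puts aluminium only on the silicon-bearing carbon, and the adduct equilibrates to the trans form. Treatment with MeLi and then MeI should give 3-[(3E,7E)-4-methyl-8-(trimethylsilyl)nona-3,7-dien-1-yl]furan F6. Iododesilylation with N-iodosuccinimide (MeCN, 0 °C), with retention, comes back to the route at 21.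

Further compounds
F1 | step 6 | methyl (2Z,4S)-4-methyl-2-(4,4,5,5-tetramethyl-1,3,2-dioxaborolan-2-yl)hepta-2,6-dienoate | C=CC[C@H](C)/C=C(/B1OC(C)(C)C(C)(C)O1)C(=O)OC
F2 | step 7 | 3-methyl-4-{[2-(trimethylsilyl)ethoxy]methoxy}furan-2(5H)-one | CC1=C(OCOCC[Si](C)(C)C)COC1=O
F3 | step 7 | tert-butyl(dimethyl)[(3-methyl-4-{[2-(trimethylsilyl)ethoxy]methoxy}furan-2-yl)oxy]silane | CC1=C(O[Si](C)(C)C(C)(C)C)OC=C1OCOCC[Si](C)(C)C
F4 | step 7 | (5S)-5-[(1S,2S)-1-hydroxy-2-methylpent-4-en-1-yl]-3-methyl-4-{[2-(trimethylsilyl)ethoxy]methoxy}furan-2(5H)-one | C=CC[C@H](C)[C@H](O)[C@@H]1OC(=O)C(C)=C1OCOCC[Si](C)(C)C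
F5 | step 13 | 3-[(3E)-4-methyl-8-(trimethylsilyl)oct-3-en-7-yn-1-yl]furan | C[Si](C)(C)C#CCC/C(C)=C/CCc1ccoc1
F6 | step 13 | 3-[(3E,7E)-4-methyl-8-(trimethylsilyl)nona-3,7-dien-1-yl]furan | C[Si](C)(C)/C(C)=C/CC/C(C)=C/CCc1ccoc1
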